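The numbers of this flask belong to no real substance.

**The dose.** The 1.20 equiv of incoming ligand is the number I reckon from, since this limiting reagent has to serve successive exchanges, of which the second, at 2900 L mol⁻¹ s⁻¹, is faster than the third, at 250 L mol⁻¹ s⁻¹.

starting complex 0.20 mM; incoming ligand 1.20 equiv; time 1.5 min

    starting complex + incoming ligand → leaving ligand + complex with one exchanged (k1 = 1700 L mol⁻¹ s⁻¹)
    complex with one exchanged + incoming ligand → leaving ligand + complex with two exchanged (k2 = 2900 L mol⁻¹ s⁻¹)
    complex with two exchanged + incoming ligand → leaving ligand + complex with three exchanged (k3 = 250 L mol⁻¹ s⁻¹)
    complex with three exchanged + incoming ligand → leaving ligand + complex with four exchanged (k4 = 140 L mol⁻¹ s⁻¹)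
    crystals ⇌ complex with three exchanged, rate k5*(cs5 - [complex with three exchanged]) while solid is left; crystals form when [complex with three exchanged] > cs5 (cs5 = 0.0034 mM, k5 = 5.0 s⁻¹)

* complex with three exchanged and crystals together at 1.5 min, in percent of the starting complex charged
* the change that raises the amount of complex with three exchanged and crystals together at 1.5 min, in percent of the starting complex charged most ("none" if none brings more than 2 percentage points) (Wednesday's / Monday's / Saturday's / none)
* amount of complex with three exchanged and crystals together at 1.5 min, in percent of the starting complex charged, after Saturday's

- Wednesday's: doubling the dissolution coefficient of step 5, all else as stated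
- Monday's: doubling the solubility in step 5, all else as stated
- Saturday's: doubling the amount of incoming ligand, all else as stated

I call the dose, put below at 1.20, the first rate constant times the time integral of the ligand concentration, so that the fraction of starting complex remaining is exp(−dose). The first step uses one equivalent per unit of dose at the start, and I freeze that use, which makes the dose equal to the charge in equivalents; the ligand's starting lifetime by the first step, 2.94 s, is shorter than 1.5 min, so I expect the dose to stop growing within the run.

**First doubt.** The use is not constant, since complex with one exchanged reacts 1.71 times as fast as starting complex, while complex with two exchanged reacts slower than starting complex, at 250 L mol⁻¹ s⁻¹ against 1700 L mol⁻¹ s⁻¹. Putting the dose into the exact two-step solution gives 1.15 equivalents used, close to the charge, so I keep the dose.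

**The third exchange.** Integrating complex with two exchanged over the dose and multiplying by 0.147, the ratio of third to first constants, I get 3.45 % for complex with three exchanged and crystals together. Step five moves material between solution and crystals, and both count, so I expect neither of its changes to bring 2 percentage points.

**Saturday's doubling.** I drop the frozen dose here and count ligand instead: two exchanges per complex leave a surplus for the third worth 40.0 % of the starting complex charged. The objection is time, but the surplus ligand's half-life by the third step, with complex with two exchanged taken at the concentration of the charge, is 13.9 s, shorter than the run. My choice is Saturday's.

The forecast gives 3.5 %, Saturday's and 37 %, holding that “the ligand is gone within seconds to tens of seconds”.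

The flask gives 3.30 %; the best change is Saturday's, worth 36 points, and it reaches 39.5 %.

**Dose again.** At 0.0223 min in the flask, the ligand's half-life is 0.052 min by the first step and 0.082 min by the second, whereas complex with two exchanged has 0.31 min by the third, longer than either. Incoming ligand stands at 0 % by 0.750 min, with complex with two exchanged at 42.8 % then. The dose predicts 30.1 % of starting complex left in the flask, which holds 29.6 %. The neighbour flask with 0.480 equiv of ligand has a predicted 61.9 % and holds 63.9 %.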